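**Retrosynthetic overview**
- Neonambiquinone A comes from site-selective O-acetylation of the vinylogous-acid OH of 3-hydroxy-2,5-bis(4-hydroxyphenyl)-1,4-benzoquinone.
- That hydroxyquinone comes from ether cleavage and mild oxidation of a 3,6-diarylbenzene-1,2,4-triol, the level of "reductively dehydrated atromentin".
- The central ring is the only ring formed. It is made by a head-to-tail [3+3] union of two C6–C3 units at the two bonds used in the fungal cyclodimerisation of 4-hydroxyphenylpyruvate: benzylic C-3 to C-1', then Dieckmann closure of C-3' onto C-1.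
- One unit is an arylpyruvate ester. The other carries its C-1 as CH2Cl, so the ring is formed one oxygen short and no deoxygenation is needed.
- Each C6–C3 unit is one step from a commercial anisyl reagent, and the two outer rings are bought.

Assumption: the SMILES has no stereocentre and no stereogenic double bond, so the target is achiral and needs no enantiocontrol. The only stereocentre met on the way is transient, racemic and erased on aromatisation.

**Step 1**
Reactants: 1 4-methoxybenzylmagnesium chloride; 2 dimethyl oxalate
Product: 3 methyl 3-(4-methoxyphenyl)-2-oxopropanoate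
Conditions: 2 (2.0 equiv), THF, −78 °C, 1 (0.25 M in THF) added dropwise; 1 M HCl quench at −78 °C
Reagents that add atoms: none
Why: Grignard mono-acylation by a dialkyl oxalate works because, with inverse addition to excess oxalate at −78 °C, the chelated magnesium hemiketal alkoxide survives until the quench, so the α-keto ester is released only on work-up and no second addition occurs; no stereocentre is formed.

**Step 2**
Reactants: 4 (4-methoxyphenyl)acetyl chloride
Product: 6 1-chloro-3-(4-methoxyphenyl)propan-2-one, via diazoketone 5 (not isolated)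
Conditions: TMSCHN2 (2.0 equiv), THF/MeCN 1:1, 0 °C to rt; then HCl (4 M in dioxane), 0 °C
Reagents that add atoms: trimethylsilyldiazomethane C[Si](C)(C)C=[N+]=[N-]; hydrogen chloride Cl
Why: Arndt–Eistert-type acylation of the diazoalkane with loss of Me3SiCl gives the α-diazoketone, which HCl protonates at carbon so that chloride displaces N2 (Nierenstein-type chloromethyl ketone synthesis), leaving the anisole ring and benzylic CH2 untouched; no stereocentre is formed.

**Step 3 (key step)**
Reactants: 3 methyl 3-(4-methoxyphenyl)-2-oxopropanoate; 6 1-chloro-3-(4-methoxyphenyl)propan-2-one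
Product: 8 3,6-bis(4-methoxyphenyl)benzene-1,2,4-triol, via diketo ester 7 (not isolated)
Conditions: 3 (1.05 equiv), NaOt-Bu (1.05 equiv), THF, −20 °C; 6, NaI (20 mol %), −20 °C to rt; then NaOt-Bu (2.5 equiv), 0 °C to rt, under argon; degassed 1 M HCl
Reagents that add atoms: none
Why: Proposed new method: this one-flask head-to-tail [3+3] union of two C6–C3 units copies the bond set of the arylpyruvate cyclodimerisation, in that the fully formed soft sodium enolate of 3 is C-alkylated by the α-halo ketone (iodide-catalysed SN2) to give 7, the more acidic C-3–H of 7 then enolises and masks the α-keto group against five-ring aldol closure, the benzyl ketone carbanion can therefore only attack the ester in a 6-exo-trig Dieckmann condensation, and loss of methoxide with enolisation to the aromatic triolate makes the closure irreversible; the closest known reaction types are the oxalate–dibenzyl ketone cyclocondensation, where a benzylic carbanion closes onto an already enolised α-keto ester, and the Claisen–Dieckmann cyclodimerisation of succinate esters, and the racemic stereocentre of 7 is erased on aromatisation.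

**Step 4**
Reactants: 8 3,6-bis(4-methoxyphenyl)benzene-1,2,4-triol
Product: 10 3-hydroxy-2,5-bis(4-hydroxyphenyl)-1,4-benzoquinone, via pentaphenol 9 (not isolated)
Conditions: BBr3 (6 equiv), CH2Cl2, −78 °C to rt, under argon; H2O, 0 °C; then FeCl3 (2.1 equiv), EtOAc/H2O, rt; product taken into aq NaHCO3 and re-acidified
Reagents that add atoms: none
Why: Lewis-acid aryl methyl ether cleavage is run at the arene level, where no quinone is present to add HBr, and the hydroxyhydroquinone core of 9 is by far the most easily oxidised site, so two equivalents of FeCl3 take it only to the 2-hydroxy-1,4-benzoquinone and leave the outer phenols alone; no stereocentre is formed.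

**Step 5**
Reactants: 10 3-hydroxy-2,5-bis(4-hydroxyphenyl)-1,4-benzoquinone
Product: 11 neonambiquinone A (3-acetoxy-2,5-bis(4-hydroxyphenyl)-1,4-benzoquinone)
Conditions: i-Pr2NEt (1.0 equiv), THF, −78 °C; AcCl (1.05 equiv), −78 to −30 °C; citrate buffer pH 4
Reagents that add atoms: acetyl chloride CC(=O)Cl
Why: This is a pKa-gated chemoselective O-acylation (vinylogous mixed-anhydride formation), because one equivalent of amine ionises only the vinylogous carboxylic acid OH (pKa about 4–5) and not the phenols (pKa about 9–10), the oxyanion captures AcCl irreversibly at low temperature, and neutral phenols are inert in the absence of free base; the product is achiral.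

**Compound list**
1 | 4-methoxybenzylmagnesium chloride | COc1ccc(C[Mg]Cl)cc1 | starting material
2 | dimethyl oxalate | COC(=O)C(=O)OC | starting material
3 | methyl 3-(4-methoxyphenyl)-2-oxopropanoate | COC(=O)C(=O)Cc1ccc(OC)cc1 | intermediate
4 | (4-methoxyphenyl)acetyl chloride | COc1ccc(CC(=O)Cl)cc1 | starting material
5 | 1-diazo-3-(4-methoxyphenyl)propan-2-one | COc1ccc(CC(=O)C=[N+]=[N-])cc1 | intermediate
6 | 1-chloro-3-(4-methoxyphenyl)propan-2-one | COc1ccc(CC(=O)CCl)cc1 | intermediate
7 | methyl 3,6-bis(4-methoxyphenyl)-2,5-dioxohexanoate (racemic) | COC(=O)C(=O)C(CC(=O)Cc1ccc(OC)cc1)c1ccc(OC)cc1 | intermediate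
8 | 3,6-bis(4-methoxyphenyl)benzene-1,2,4-triol | COc1ccc(cc1)-c1cc(O)c(-c2ccc(OC)cc2)c(O)c1O | intermediate
9 | 3,6-bis(4-hydroxyphenyl)benzene-1,2,4-triol | Oc1ccc(cc1)-c1cc(O)c(-c2ccc(O)cc2)c(O)c1O | intermediate
10 | 3-hydroxy-2,5-bis(4-hydroxyphenyl)-1,4-benzoquinone | OC1=C(c2ccc(O)cc2)C(=O)C=C(c2ccc(O)cc2)C1=O | intermediate
11 | neonambiquinone A | CC(=O)OC1=C(c2ccc(O)cc2)C(=O)C=C(c2ccc(O)cc2)C1=O | target

**Total step count:** 5. **Longest linear sequence:** 4 (step 1 or step 2, then steps 3, 4 and 5).

**Three steps most likely to fail**

Step 3 may fail through O-alkylation, through Feist–Benary furan formation by aldol attack on the ketone of 6, or through Favorskii loss of 6. The fallback sets out from 1 and comes back at 8.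
- Two equivalents of 1 are added to 1,4-dimethylpiperazine-2,3-dione (THF, 0 °C, acid work-up), a cyclic oxamide whose tetrahedral adducts hold until the quench. This gives 1,4-bis(4-methoxyphenyl)butane-2,3-dione F1.
- The mono-enolate of F1 (NaOt-Bu, THF) is alkylated with methyl bromoacetate, an electrophile that cannot enter Feist–Benary or Favorskii chemistry. This gives methyl 3,6-bis(4-methoxyphenyl)-4,5-dioxohexanoate F2.
- More NaOt-Bu closes the same six-membered ring by Dieckmann attack of the remaining benzylic carbanion on the ester, giving 8 after enolisation.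

Step 5 may fail through acetylation of the phenols or acetyl transfer from the quinone oxygen to a phenol. The fallback sets out from 10 and comes back at 11, and it replaces pKa control by protecting groups.
- TBSCl (3.5 equiv) and imidazole in DMF give the tris(tert-butyldimethylsilyl) ether F4.
- The silyl vinylogous ester of F4 falls off on work-up with aqueous citric acid in THF. This leaves 3-hydroxy-2,5-bis[4-(tert-butyldimethylsilyloxy)phenyl]-1,4-benzoquinone F5.
- Ac2O and pyridine at 0 °C acetylate the only free OH, giving 3-acetoxy-2,5-bis[4-(tert-butyldimethylsilyloxy)phenyl]-1,4-benzoquinone F6.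
- HF·pyridine in THF at 0 °C is acidic and non-nucleophilic. It removes both aryl silyl ethers without touching the acetoxyquinone and gives 11.

Step 4 may fail through partial air oxidation of 8 during isolation, incomplete cleavage from insoluble borates, or over-oxidation. The fallback sets out from 8 and comes back at 10, and it changes the redox level at which the material is purified and deprotected.
- Crude 8 is oxidised at once with FeCl3 in EtOAc/H2O to 3-hydroxy-2,5-bis(4-methoxyphenyl)-1,4-benzoquinone F3. This is a bench-stable acid that is purified through its bicarbonate-soluble salt.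
- The OH-deactivated quinone F3 is a poor acceptor for bromide. It is then demethylated with BBr3 (CH2Cl2, −78 to 0 °C, ice quench) to give 10 directly.

**Further compounds**
F1 | step 3 | 1,4-bis(4-methoxyphenyl)butane-2,3-dione | COc1ccc(CC(=O)C(=O)Cc2ccc(OC)cc2)cc1
F2 | step 3 | methyl 3,6-bis(4-methoxyphenyl)-4,5-dioxohexanoate (racemic) | COC(=O)CC(c1ccc(OC)cc1)C(=O)C(=O)Cc1ccc(OC)cc1
F3 | step 4 | 3-hydroxy-2,5-bis(4-methoxyphenyl)-1,4-benzoquinone | OC1=C(c2ccc(OC)cc2)C(=O)C=C(c2ccc(OC)cc2)C1=O
F4 | step 5 | 3-(tert-butyldimethylsilyloxy)-2,5-bis[4-(tert-butyldimethylsilyloxy)phenyl]-1,4-benzoquinone | CC(C)(C)[Si](C)(C)OC1=C(c2ccc(O[Si](C)(C)C(C)(C)C)cc2)C(=O)C=C(c2ccc(O[Si](C)(C)C(C)(C)C)cc2)C1=O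
F5 | step 5 | 3-hydroxy-2,5-bis[4-(tert-butyldimethylsilyloxy)phenyl]-1,4-benzoquinone | OC1=C(c2ccc(O[Si](C)(C)C(C)(C)C)cc2)C(=O)C=C(c2ccc(O[Si](C)(C)C(C)(C)C)cc2)C1=O
F6 | step 5 | 3-acetoxy-2,5-bis[4-(tert-butyldimethylsilyloxy)phenyl]-1,4-benzoquinone | CC(=O)OC1=C(c2ccc(O[Si](C)(C)C(C)(C)C)cc2)C(=O)C=C(c2ccc(O[Si](C)(C)C(C)(C)C)cc2)C1=O
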